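## Structural features

The target is a bicyclic triamine in which a 1,2,3,6-tetrahydropyridine (ring A: N1, C2, C3=C4, C5, C6) shares its N1–C6 bond with a 13-membered lactam (N1, C6, C7, C8(=O), N9, C10–C13, N14, C15–C17). N1 is a tertiary amine flanked by the only two stereocentres: C2 (S), allylic to C3=C4 and carrying the 2-oxoheptyl chain, and C6 (R), carrying the C7 methylene of the lactam. The two branches are trans across ring A. N9 is a secondary lactam nitrogen and N14 a free secondary amine, so the compound is polar and strongly basic. The fragile unit is the β-amino ketone N1–C2–CH2–C(=O): β-elimination of N1 would open ring A to a dienone, and re-addition would scramble C2. The isolated C3=C4 bond must stay in place and rules out hydrogenolytic deprotection. The real difficulty is the trans-2,6 relation around a fully substituted nitrogen that is part of a macrocycle, since any plan that alkylates N1 last must do so between two branched carbons. The key step uses the fact that C2 is both α to N1 and allylic: ring A is what an iminium ion N1=C2 gives when a C3–C4 vinylsilane, hung from C6 through C5, closes onto it while N1 already carries the macrocycle.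

## Logic of the disconnections

**21 ⇐ 20 ⇐ 19.** The N14–H bond is traced back to its carbamate and the side-chain C=O to a C≡C bond (the carbonyl C–O bonds are cut to water). The reason is that the β-amino ketone is the most fragile element, whereas the alkyne is inert, linear and slim. The gain is a robust precursor, 19, that carries no ketone. The demand is that water adds only at the alkyne carbon remote from N1, and that everything after the ketone appears stays acidic and cool.

**19 ⇐ 16 + 17.** The bonds N1–C2 and C2–C3 are cut. This removes ring A, the C2 stereocentre and all seven side-chain carbons at once, and leaves a monocyclic amine with one stereocentre. The demand is condensation of N1–H at the aldehyde carbon of 17, a Z-vinylsilane at C3–C4, trans induction from C6, and survival of the N14 carbamate under the acid used.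

**16 ⇐ 14 (through 15).** The lactam bond N9–C8 is cut. It is the only ring bond that forms irreversibly between two unhindered termini (a primary amine and an unbranched CH2–CO2H). The gain is an open chain. The demand is high dilution, and that the branched N1–H does not compete for the activated carboxyl.

**14 ⇐ 13 ⇐ 12.** No skeletal bond is cut: the N9 amine is traced to an imide and the acid to a methyl ester. The imide is removed first because aqueous base would open it to a phthalamate. The demand is that hydrazinolysis spares the ester and the alkene.

**12 ⇐ 11.** The two vinylic C–H bonds are removed, so the Z-vinylsilane comes from a silylalkyne by syn-hydrogenation. The geometry is then fixed by mechanism, and the acid-tolerant alkynylsilane can be carried through the one strongly acidic step. The demand is that reduction stops at the alkene.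

**11 ⇐ 4 + 9 (through 10).** The bond N1–C17 is cut by a reductive-amination retron. It joins two halves of similar size at an unbranched carbon and leaves N1 as the secondary amine the key step needs. The demand is monoalkylation and a reductant that spares the imide.

**9 ⇐ 8 ⇐ 5 + 6 (through 7).** The bonds N14–C13 and N14–CO2tBu are cut, and C17 is adjusted from alcohol to aldehyde. Both building blocks are commercial. The demand is mono-N-alkylation of 5 and an oxidation that stops at the aldehyde.

**4 ⇐ 3 ⇐ 1 (through 2).** The C–Si bond is cut and the ester and free amine are traced back to the acid and carbamate of 1. Compound 1 supplies C6 in the correct configuration, together with C5–C8 and the two alkyne carbons that become C3 and C4. The demand is C-silylation in the presence of two more acidic sites.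

## Other disconnections considered

**Alternative 1:** The cut is C3=C4 of ring A by olefin metathesis, with C2, C3 and the first side-chain carbons drawn from a cyclopentene. In the forward sense, the ammonium salt of A1 would be treated with second-generation Hoveyda–Grubbs catalyst. A1 is a tertiary amine whose N1 carries a cis-4-silyloxycyclopent-2-enyl group, the C6 homoallyl unit with its CH2CO2Me arm, and the protected chain. Ring opening of the cyclopentene and closure onto the homoallyl alkene should give A2, ring A with C3=C4 and a CH2–CH(OSi)–CH=CH2 chain at C2.

- In its favour: both stereocentres exist before ring A forms (C2 from the cyclopentenyl carbon, C6 from the homoallylamine), so the trans relation is not a matter of transition-state selectivity. On this point it is better than the chosen plan. The placement of the ring alkene is equally unambiguous in both plans. The step is catalytic and free of the acid and silicon issues.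
- Against it: A1 requires N1 to be assembled between two branched carbons by N-alkylation, the hindered bond formation the chosen plan avoids. The basic nitrogen must be masked as a salt to protect the ruthenium carbene. The side chain of A2 is three carbons short and at the wrong oxidation level, so it needs desilylation, oxidation and chain extension in the presence of the ring alkene, through β-amino enone intermediates prone to elimination. The macrocycle is still to be closed.
- Comparison: stereochemically safer, but it postpones both the ketone chain and the macrocycle, and should be several steps longer after its key step than the single operation the chosen plan needs.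

**Alternative 2:** The cut is C6–C7, which also opens the 13-membered ring; ring A is kept as a lactam (C6=O). In the forward sense, A3 is the ring A lactam whose N1 carries the triamine chain ending in a malonamic acid. It would be hydrosilylated at C6 with IrCl(CO)(PPh3)2 and 1,1,3,3-tetramethyldisiloxane. Acid would release the iminium ion N1=C6, and the malonamic acid carbon would trap it with loss of CO2 to give A4, the ketal-protected N14-Boc bicycle.

- In its favour: the ketone travels as a ketal, so no late alkyne hydration is needed; on this point it is better than the chosen plan. The iridium catalyst should distinguish the tertiary lactam from the secondary amide and the carbamate. One event makes the C–C bond, the C6 stereocentre and the macrocycle. The trans outcome rests on the same strain argument (attack anti to a pseudoaxial C2 branch), which is equal to the chosen plan.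
- Against it: a weak carbon nucleophile has to close a 13-membered ring at high dilution. While it waits, the iminium ion can lose a C5 proton to a conjugated dienamine, which would move the ring alkene or invite attack at C4. Decarboxylation without C–C formation is a dead end. The free acid and N–H groups consume silane, and ketal and Boc must survive the acid release.
- Comparison: more convergent on paper and free of the hydration risk, but mechanistically it stacks three selectivity problems in one step where the chosen plan separates macrocyclisation from ring A formation. Step economy is about equal, since the enantioenriched ring A lactam must be made first.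

**Alternative 3:** The cut is N1–C6, with ring A derived from a 2,5-disubstituted furan. In the forward sense, the furan A5 (a Boc-protected furfurylamine with the ketal chain, and CH2CO2Me at the other α-position) would be methoxylated anodically in methanol and hydrolysed with mild acid. The resulting cis-enedione would be captured at its C6 ketone by the carbamate nitrogen to give the 6-hydroxy-2H-pyridin-3-one A6.

- In its favour: a reagent-free, scalable oxidation; a simple precursor whose C2 stereocentre can come from a chiral furfurylamine; the ketone carried as a ketal (better than the chosen plan on that point); and no silicon chemistry.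
- Against it: A6 has the wrong oxidation pattern (C3=O and C4=C5 where the target has C3=C4 and no oxygen). It would need ionisation and reduction at C6, carbonyl reduction and a reductive 1,3-transposition of the allylic alcohol. Hydride is expected to enter the N-acyliminium ion anti to the pseudoaxial C2 branch, which places the C6 arm cis to it, the wrong relation. N1 must then be alkylated between two branches after Boc removal, and the macrocycle closed last.
- Comparison: the key step itself is as reliable as the chosen one, but the structural mismatch afterwards, the unsecured trans relation and the late hindered N-alkylation make it clearly longer and less safe.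

Key step: step 10

Remark on numbering and descriptors: the labels N1, C2, C3=C4, C5, C6, C7, C8(=O), N9, C10–C13, N14, C15–C17 are used for the macrocyclic compounds. The spatial arrangement at C2 is identical in 19, 20 and 21; the descriptor is R in 19 and S in 20 and 21 only because the alkynyl carbon outranks C3 whereas the CH2 of the oxoheptyl chain does not.

Remark on the structures: a check of the descriptors finds them consistent. The (R) centre of 1 maps onto C6 (R) throughout. The vinylsilane has to be Z (silicon cis to C5) for ipso attack with retention to give the cis ring alkene. The trans product 19 corresponds to the (2S,6R) target. The precursor is therefore kept as it stands. The refinements concern its handling: the only strongly acidic step comes before the vinylsilane exists, and the acid in the cyclisation is limited to one equivalent so that the N14 carbamate survives.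

Assumption: 1, 5, 6 and 17 are taken as commercial.

## Route

**Step 1**
Reactants: 1 (R)-3-(tert-butoxycarbonylamino)hex-5-ynoic acid
Product: 3 (R)-3-(tert-butoxycarbonylamino)-6-(trimethylsilyl)hex-5-ynoic acid, via trisilylated ester 2 (not isolated)
Conditions: LiN(iPr)2 (3.3 equiv), THF, −78 °C; Me3SiCl (3.5 equiv), −78 → 0 °C; 10% aq. citric acid
Reagents that add atoms: chlorotrimethylsilane, C[Si](C)(C)Cl
Why: Deprotonation of CO2H, carbamate N–H and alkyne C–H gives a trilithio species whose carboxylate resists enolisation at −78 °C; the acetylide is silylated on carbon, and the O- and N-silyl groups of 2 are hydrolysed in the acidic work-up (acetylide C-silylation through a polyanion). The stereocentre is not involved.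

**Step 2**
Reactants: 3 (R)-3-(tert-butoxycarbonylamino)-6-(trimethylsilyl)hex-5-ynoic acid
Product: 4 methyl (R)-3-amino-6-(trimethylsilyl)hex-5-ynoate hydrochloride
Conditions: HCl (3 M in MeOH), 0 °C → rt
Reagents that add atoms: methanol, CO; hydrogen chloride, Cl
Why: Methanolic HCl should effect Fischer esterification and acidolysis of the Boc group in one operation; the alkynylsilane is far less prone to protodesilylation than the later vinylsilane, which is why this step precedes the semireduction.

**Step 3**
Reactants: 5 3-aminopropan-1-ol (3 equiv); 6 N-(4-bromobutyl)phthalimide
Product: 8 tert-butyl N-(3-hydroxypropyl)-N-(4-phthalimidobutyl)carbamate, via secondary amine 7 (not isolated)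
Conditions: K2CO3, MeCN, rt; aqueous wash; Boc2O, CH2Cl2, rt
Reagents that add atoms: di-tert-butyl dicarbonate, CC(C)(C)OC(=O)OC(=O)OC(C)(C)C
Why: SN2 N-alkylation with the amine in excess to suppress dialkylation (the water-soluble excess is washed out), followed by chemoselective carbamoylation of the secondary amine in the presence of the primary alcohol.

**Step 4**
Reactants: 8 tert-butyl N-(3-hydroxypropyl)-N-(4-phthalimidobutyl)carbamate
Product: 9 tert-butyl N-(3-oxopropyl)-N-(4-phthalimidobutyl)carbamate
Conditions: PhI(OAc)2 (1.1 equiv), 2,2,6,6-tetramethylpiperidin-1-oxyl (10 mol %), CH2Cl2, rt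
Reagents that add atoms: none
Why: Oxoammonium-mediated oxidation of the primary alcohol should stop at the aldehyde under anhydrous conditions and leave carbamate and imide untouched; the β-carbamoyl aldehyde is used without storage.

**Step 5**
Reactants: 4 methyl (R)-3-amino-6-(trimethylsilyl)hex-5-ynoate hydrochloride; 9 tert-butyl N-(3-oxopropyl)-N-(4-phthalimidobutyl)carbamate
Product: 11 methyl (R)-3-[3-[tert-butoxycarbonyl(4-phthalimidobutyl)amino]propylamino]-6-(trimethylsilyl)hex-5-ynoate, via aldimine 10 (not isolated)
Conditions: Et3N (1.0 equiv), 4 Å MS, ClCH2CH2Cl, rt; NaBH(OAc)3 (1.5 equiv), rt; aq. NaHCO3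
Reagents that add atoms: none
Why: Reductive amination: the liberated α-branched primary amine condenses with the aldehyde, and NaBH(OAc)3 reduces the imine but not the imide or ester; branching at the amine carbon and 1:1 stoichiometry disfavour a second alkylation. The stereocentre is untouched.

**Step 6**
Reactants: 11 methyl (R)-3-[3-[tert-butoxycarbonyl(4-phthalimidobutyl)amino]propylamino]-6-(trimethylsilyl)hex-5-ynoate
Product: 12 methyl (3R,5Z)-3-[3-[tert-butoxycarbonyl(4-phthalimidobutyl)amino]propylamino]-6-(trimethylsilyl)hex-5-enoate
Conditions: H2 (1 atm), Pd/CaCO3 poisoned with Pb(OAc)2, quinoline, EtOAc, rt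
Reagents that add atoms: none
Why: Syn delivery of hydrogen on the poisoned palladium surface gives the Z-vinylsilane (Lindlar-type semihydrogenation); the bulky silyl group and the amine both retard over-reduction.

**Step 7**
Reactants: 12 methyl (3R,5Z)-3-[3-[tert-butoxycarbonyl(4-phthalimidobutyl)amino]propylamino]-6-(trimethylsilyl)hex-5-enoate
Product: 13 methyl (3R,5Z)-3-[3-[(4-aminobutyl)(tert-butoxycarbonyl)amino]propylamino]-6-(trimethylsilyl)hex-5-enoate
Conditions: N2H4·H2O (1.5 equiv), EtOH, rt, under Ar
Reagents that add atoms: none
Why: Ing–Manske hydrazinolysis: the imide carbonyls are far more electrophilic than the unactivated methyl ester, so a small excess of hydrazine at room temperature should free N9 without hydrazide formation; air is excluded so that no diimide forms to reduce the alkene.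

**Step 8**
Reactants: 13 methyl (3R,5Z)-3-[3-[(4-aminobutyl)(tert-butoxycarbonyl)amino]propylamino]-6-(trimethylsilyl)hex-5-enoate
Product: 14 (3R,5Z)-3-[3-[(4-aminobutyl)(tert-butoxycarbonyl)amino]propylamino]-6-(trimethylsilyl)hex-5-enoic acid
Conditions: LiOH·H2O (1.5 equiv), THF/MeOH/H2O, 0 °C → rt; 1 M HCl to pH 7
Reagents that add atoms: lithium hydroxide, [Li+].[OH-]
Why: Saponification by acyl–oxygen cleavage; vinylsilane, carbamate and amines are stable to aqueous LiOH, and the amino acid is taken on as the neutral zwitterion.

**Step 9**
Reactants: 14 (3R,5Z)-3-[3-[(4-aminobutyl)(tert-butoxycarbonyl)amino]propylamino]-6-(trimethylsilyl)hex-5-enoic acid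
Product: 16 tert-butyl (6R)-8-oxo-6-[(Z)-3-(trimethylsilyl)prop-2-enyl]-1,5,9-triazacyclotridecane-1-carboxylate (the N14-Boc 13-membered lactam with N1–H), via acyl azide 15 (not isolated)
Conditions: (PhO)2P(O)N3 (1.5 equiv), NaHCO3 (5 equiv), DMF (1 mM), 0 → 4 °C
Reagents that add atoms: none
Why: Macrolactamisation through the acyl azide: at high dilution the unhindered primary amine N9 attacks C8 and closes the 13-membered ring (13-exo-trig); the branched N1–H could only form a four-membered lactam and should not compete at this temperature, which also holds back Curtius rearrangement.

**Step 10**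
Reactants: 16 tert-butyl (6R)-8-oxo-6-[(Z)-3-(trimethylsilyl)prop-2-enyl]-1,5,9-triazacyclotridecane-1-carboxylate; 17 oct-2-ynal (1.3 equiv)
Product: 19 (2R,6R)-2-(hept-1-ynyl) N14-Boc bicyclic lactam (ring A N1/C2/C3=C4/C5/C6 fused at N1–C6 to the 13-membered lactam; C2 and C6 branches trans), via alkynyl iminium ion 18 (not isolated)
Conditions: 10-camphorsulfonic acid (1.05 equiv), 4 Å MS, MeCN, rt then 60 °C; aq. NaHCO3
Reagents that add atoms: none
Why: The ammonium salt of 16 condenses with 17 to the (E)-alkynyl iminium ion 18 (N1=C2); reversible side equilibria such as an aminal with N9–H drain back into this ion. The silicon-bearing carbon C3 of the Z-vinylsilane attacks C2 through a chair-like six-membered transition state, and the cation that develops at C4, β to silicon, collapses by loss of the silyl group, so the double bond ends at C3=C4 (ipso substitution with retention, hence the need for the Z isomer). The closest known reaction type is the iminium ion–vinylsilane (aza-silyl-Prins) cyclisation of N-alkyl (Z)-4-silylbut-3-enylamines with aldehydes to 1,2,5,6-tetrahydropyridines. Ring A closes in the 6-endo-trig mode at the iminium carbon, the vinylsilane π bond being endocyclic as well. The new stereocentre C2 is controlled by C6: to avoid eclipsing the in-plane N1–C17 bond the C6–C7 bond sits axial, the slim alkynyl group of the (E)-iminium ion sits equatorial, and a 1,3-diaxial arrangement of both is excluded, which places the two branches trans (2R,6R). A 2-aza-Cope shift to the C6 iminium ion and allylsilane, followed by re-closure, would lead through the same chair to the same constitution and the same trans isomer. The step needs 1,2- rather than 1,4-addition of N1–H to the ynal, which the protonated amine, the reversible carbinolamine formation and the substituted β-carbon should secure; it also needs the carbamate to survive, which it should because the single equivalent of acid is bound as ammonium or iminium salt. N1 receives its third substituent from the macrocycle, so no alkylation of a hindered amine follows.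

**Step 11**
Reactants: 19 (2R,6R)-2-(hept-1-ynyl) N14-Boc bicyclic lactam
Product: 21 (2S,6R)-2-(2-oxoheptyl) bicyclic lactam with free N14–H (the target), via N14-Boc ketone 20 (not isolated)
Conditions: NaAuCl4·2H2O (5 mol %), TsOH·H2O (1.1 equiv), MeOH/H2O 10:1, 50 °C; then HCl (4 M in dioxane), rt; cold aq. NaHCO3
Reagents that add atoms: water, O
Why: Trivalent gold activates the alkyne and the oxygen nucleophile adds at the carbon remote from the protonated N1, because the ammonium group destabilises positive charge at the proximal carbon; this gives the β-amino ketone 20 (gold-catalysed alkyne hydration directed by a propargylic heteroatom). Acidolysis then removes the Boc group while N1 stays protonated, which suppresses β-elimination; C2 and C6 are not touched, and only the descriptor at C2 changes.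

## Compound list

1 | (R)-3-(tert-butoxycarbonylamino)hex-5-ynoic acid | C#CC[C@@H](NC(=O)OC(C)(C)C)CC(=O)O | starting material
2 | trimethylsilyl (R)-3-[tert-butoxycarbonyl(trimethylsilyl)amino]-6-(trimethylsilyl)hex-5-ynoate | C[Si](C)(C)C#CC[C@@H](N([Si](C)(C)C)C(=O)OC(C)(C)C)CC(=O)O[Si](C)(C)C | intermediate (not isolated)
3 | (R)-3-(tert-butoxycarbonylamino)-6-(trimethylsilyl)hex-5-ynoic acid | C[Si](C)(C)C#CC[C@@H](NC(=O)OC(C)(C)C)CC(=O)O | intermediate
4 | methyl (R)-3-amino-6-(trimethylsilyl)hex-5-ynoate hydrochloride | C[Si](C)(C)C#CC[C@@H](N)CC(=O)OC.Cl | intermediate
5 | 3-aminopropan-1-ol | NCCCO | starting material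
6 | N-(4-bromobutyl)phthalimide | O=C1c2ccccc2C(=O)N1CCCCBr | starting material
7 | N-[4-(3-hydroxypropylamino)butyl]phthalimide | O=C1c2ccccc2C(=O)N1CCCCNCCCO | intermediate (not isolated)
8 | tert-butyl N-(3-hydroxypropyl)-N-(4-phthalimidobutyl)carbamate | O=C1c2ccccc2C(=O)N1CCCCN(CCCO)C(=O)OC(C)(C)C | intermediate
9 | tert-butyl N-(3-oxopropyl)-N-(4-phthalimidobutyl)carbamate | O=CCCN(CCCCN1C(=O)c2ccccc2C1=O)C(=O)OC(C)(C)C | intermediate
10 | methyl (R)-3-[(E)-3-[tert-butoxycarbonyl(4-phthalimidobutyl)amino]propylideneamino]-6-(trimethylsilyl)hex-5-ynoate | C[Si](C)(C)C#CC[C@@H](/N=C/CCN(CCCCN1C(=O)c2ccccc2C1=O)C(=O)OC(C)(C)C)CC(=O)OC | intermediate (not isolated)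
11 | methyl (R)-3-[3-[tert-butoxycarbonyl(4-phthalimidobutyl)amino]propylamino]-6-(trimethylsilyl)hex-5-ynoate | C[Si](C)(C)C#CC[C@@H](NCCCN(CCCCN1C(=O)c2ccccc2C1=O)C(=O)OC(C)(C)C)CC(=O)OC | intermediate
12 | methyl (3R,5Z)-3-[3-[tert-butoxycarbonyl(4-phthalimidobutyl)amino]propylamino]-6-(trimethylsilyl)hex-5-enoate | C[Si](C)(C)/C=C\C[C@@H](NCCCN(CCCCN1C(=O)c2ccccc2C1=O)C(=O)OC(C)(C)C)CC(=O)OC | intermediate
13 | methyl (3R,5Z)-3-[3-[(4-aminobutyl)(tert-butoxycarbonyl)amino]propylamino]-6-(trimethylsilyl)hex-5-enoate | C[Si](C)(C)/C=C\C[C@@H](NCCCN(CCCCN)C(=O)OC(C)(C)C)CC(=O)OC | intermediate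
14 | (3R,5Z)-3-[3-[(4-aminobutyl)(tert-butoxycarbonyl)amino]propylamino]-6-(trimethylsilyl)hex-5-enoic acid | C[Si](C)(C)/C=C\C[C@@H](NCCCN(CCCCN)C(=O)OC(C)(C)C)CC(=O)O | intermediate
15 | (3R,5Z)-3-[3-[(4-aminobutyl)(tert-butoxycarbonyl)amino]propylamino]-6-(trimethylsilyl)hex-5-enoyl azide | C[Si](C)(C)/C=C\C[C@@H](NCCCN(CCCCN)C(=O)OC(C)(C)C)CC(=O)N=[N+]=[N-] | intermediate (not isolated)
16 | tert-butyl (6R)-8-oxo-6-[(Z)-3-(trimethylsilyl)prop-2-enyl]-1,5,9-triazacyclotridecane-1-carboxylate (N14-Boc lactam, N1–H, silylallyl group at C6) | C[Si](C)(C)/C=C\C[C@@H]1CC(=O)NCCCCN(C(=O)OC(C)(C)C)CCCN1 | intermediate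
17 | oct-2-ynal | CCCCCC#CC=O | starting material
18 | (E)-N1-(oct-2-ynylidene)iminium ion of 16 | C[Si](C)(C)/C=C\C[C@@H]1CC(=O)NCCCCN(C(=O)OC(C)(C)C)CCC/[N+]1=C\C#CCCCCC | intermediate (not isolated)
19 | (2R,6R)-2-(hept-1-ynyl) N14-Boc bicyclic lactam, C3=C4, branches at C2 and C6 trans | CCCCCC#C[C@H]1C=CC[C@@H]2CC(=O)NCCCCN(C(=O)OC(C)(C)C)CCCN21 | intermediate
20 | (2S,6R)-2-(2-oxoheptyl) N14-Boc bicyclic lactam | CCCCCC(=O)C[C@H]1C=CC[C@@H]2CC(=O)NCCCCN(C(=O)OC(C)(C)C)CCCN21 | intermediate (not isolated)
21 | (2S,6R)-2-(2-oxoheptyl) bicyclic lactam with free N14–H | CCCCCC(=O)C[C@H]1C=CC[C@@H]2CC(=O)NCCCCNCCCN21 | target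

## Step count and least certain steps

Total: 11 steps. Longest linear sequence: 9 steps (1 → 21 through steps 1, 2, 5–11; the branch from 5 and 6 through steps 3 and 4 is equally long).

**Step 10 (key step).** Three processes threaten it:
- Conjugate addition of N1–H to the ynal in place of condensation at the aldehyde carbon.
- Loss of stereochemical fidelity: the chair with an equatorial C6 branch would give the cis isomer, and passage through the aza-Cope manifold by a less favoured chair would erode enantiopurity, because C6 is transiently planar there.
- Protodesilylation of the vinylsilane if free acid accumulates.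

The fallback replaces the ynal by a saturated aldehyde that carries the ketone masked; it sets out from 16 and comes back at 21. Commercial ethyl 3-oxooctanoate would be ketalised with 2,2-dimethylpropane-1,3-diol (TsOH, toluene, water separator) to ethyl 2-(5,5-dimethyl-2-pentyl-1,3-dioxan-2-yl)acetate F1. Reduction with iBu2AlH at −78 °C would give 2-(5,5-dimethyl-2-pentyl-1,3-dioxan-2-yl)acetaldehyde F2. Condensation of F2 with the camphorsulfonate salt of 16 would give the saturated iminium ion F3, which has no conjugate position. The same vinylsilane closure would then give the ketal-protected N14-Boc bicycle F4. Aqueous HCl in THF would remove ketal and carbamate together to give 21, so step 11 is bypassed as well. The stereochemical argument is unchanged, so this fallback answers the chemoselectivity risk and not the selectivity risk.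

**Step 11.** Three processes threaten it:
- Attack of water at the proximal alkyne carbon.
- β-Elimination of N1 from the new β-amino ketone on warming, which opens ring A and epimerises C2 on re-closure.
- Deactivation of gold by nitrogen coordination.

The fallback installs the oxygen by borylation and oxidation; it sets out from 19 and comes back at 20. CuCl/NaOtBu/PCy3-catalysed addition of B2pin2 with MeOH as proton source (syn borylcupration, boron going to the alkyne carbon remote from the propargylic nitrogen) would give the alkenyl boronate F5. Oxidation with NaBO3·4H2O in THF/H2O would give the enol and hence 20, which is deprotected as in the second stage of step 11.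

**Step 9.** The likely failures are intermolecular acylation leading to cyclic dimers and oligomers, Curtius rearrangement of the acyl azide if the mixture warms, and poor solubility of the zwitterion. The fallback is a metal-templated aminolysis of the ester; it sets out from 13 and comes back at 16, omitting step 8. Amino ester 13 would be heated with Sb(OEt)3 in benzene over 4 Å MS. Trivalent antimony should bind N1 and N9 as amides and deliver N9 to the ester carbonyl C8 through a six-membered array (antimony-templated lactamisation of polyamino esters). No new compound is made (F0).

**Step 1.** The likely failures are incomplete metalation of the alkyne in a sparingly soluble polylithiated salt and competing deprotonation α to the carboxylate. The fallback avoids strong base; it sets out from 1 and comes back at 4. MeI/KHCO3 in DMF would give methyl (R)-3-(tert-butoxycarbonylamino)hex-5-ynoate F6. Zn(OTf)2/Et3N/Me3SiCl in CH2Cl2 (a zinc acetylide formed with an amine base that cannot enolise the ester) would give methyl (R)-3-(tert-butoxycarbonylamino)-6-(trimethylsilyl)hex-5-ynoate F7. HCl in MeOH would then remove the carbamate and give 4.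

## Further compounds

F1 | step 10 | ethyl 2-(5,5-dimethyl-2-pentyl-1,3-dioxan-2-yl)acetate | CCCCCC1(CC(=O)OCC)OCC(C)(C)CO1
F2 | step 10 | 2-(5,5-dimethyl-2-pentyl-1,3-dioxan-2-yl)acetaldehyde | CCCCCC1(CC=O)OCC(C)(C)CO1
F3 | step 10 | (E)-iminium ion of 16 and F2 | C[Si](C)(C)/C=C\C[C@@H]1CC(=O)NCCCCN(C(=O)OC(C)(C)C)CCC/[N+]1=C\CC1(CCCCC)OCC(C)(C)CO1
F4 | step 10 | (2S,6R)-2-[(5,5-dimethyl-2-pentyl-1,3-dioxan-2-yl)methyl] N14-Boc bicyclic lactam | CCCCCC1(OCC(C)(C)CO1)C[C@H]1C=CC[C@@H]2CC(=O)NCCCCN(C(=O)OC(C)(C)C)CCCN21
F5 | step 11 | N14-Boc bicyclic lactam with a (Z)-2-(pinacolboryl)hept-1-enyl group at C2, configuration as in 19 | CCCCC/C(=C\[C@H]1C=CC[C@@H]2CC(=O)NCCCCN(C(=O)OC(C)(C)C)CCCN21)B1OC(C)(C)C(C)(C)O1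
F0 | step 9 | none | none
F6 | step 1 | methyl (R)-3-(tert-butoxycarbonylamino)hex-5-ynoate | C#CC[C@@H](NC(=O)OC(C)(C)C)CC(=O)OC
F7 | step 1 | methyl (R)-3-(tert-butoxycarbonylamino)-6-(trimethylsilyl)hex-5-ynoate | C[Si](C)(C)C#CC[C@@H](NC(=O)OC(C)(C)C)CC(=O)OC
A1 | alternative 1 | methyl 3-[N-(cis-4-(tert-butyldimethylsilyloxy)cyclopent-2-enyl)-N-[3-[tert-butoxycarbonyl(4-phthalimidobutyl)amino]propyl]amino]hex-5-enoate | C1=C[C@H](O[Si](C)(C)C(C)(C)C)C[C@@H]1N(CCCN(C(=O)OC(C)(C)C)CCCCN2C(=O)c3ccccc3C2=O)[C@H](CC=C)CC(=O)OC
A2 | alternative 1 | trans-2,6-disubstituted 1,2,3,6-tetrahydropyridine with a 2-silyloxybut-3-enyl chain at C2 | C=C[C@H](O[Si](C)(C)C(C)(C)C)C[C@H]1C=CC[C@H](CC(=O)OC)N1CCCN(C(=O)OC(C)(C)C)CCCCN1C(=O)c2ccccc2C1=O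
A3 | alternative 2 | ring A lactam (C6=O) with the ketal chain at C2 and the N1 chain ending in a malonamic acid | CCCCCC1(OCCO1)C[C@H]1C=CCC(=O)N1CCCN(C(=O)OC(C)(C)C)CCCCNC(=O)CC(=O)O
A4 | alternative 2 | N14-Boc, dioxolane-protected target bicycle | CCCCCC1(OCCO1)C[C@H]1C=CC[C@@H]2CC(=O)NCCCCN(C(=O)OC(C)(C)C)CCCN21
A5 | alternative 3 | methyl 2-[5-[1-(tert-butoxycarbonylamino)-2-(2-pentyl-1,3-dioxolan-2-yl)ethyl]furan-2-yl]acetate | CCCCCC1(OCCO1)C[C@H](NC(=O)OC(C)(C)C)c1ccc(CC(=O)OC)o1
A6 | alternative 3 | N-Boc 6-hydroxy-2H-pyridin-3(6H)-one with the ketal chain at C2 and CH2CO2Me at C6 | CCCCCC1(OCCO1)C[C@@H]1N(C(=O)OC(C)(C)C)C(O)(CC(=O)OC)C=CC1=O
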